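**Strategy.** The 3‑palmitoyloxy β‑ring (carotenoid numbering: C1 gem‑dimethyl, C3 carbinol, C5 methyl‑bearing, C6 chain‑bearing) is not made as a six‑membered ring. Its C3 stereocentre is set on a cyclopentanone. A regioselective one‑carbon ring enlargement with diazoethane then inserts C5, methyl group included, between the carbonyl carbon C6 and the C4 methylene. The precursor is (S)‑3,3‑dimethyl‑4‑oxocyclopentyl palmitate. The step exploits the quaternary carbon C1 beside the C6 carbonyl, which blocks migration on that side and later forces the enol triflate into the C5=C6 position. Stille coupling and salt formation give the β‑C15 phosphonium salt; the ε‑C15 salt comes from α‑ionone. Two Wittig reactions with the C10 dialdehyde assemble the diester.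

Key step: step 4

Remark: the sense of induction of the chiral catalysts in steps 2 and 11 is assigned by analogy with simple cyclic enones; if a first run (configuration assigned by derivatisation) shows the opposite sense, the antipodal ligand is used.

**Step 1**
Reactants: 1 2,2‑dimethylcyclopentan‑1‑one
Product: 2 5,5‑dimethylcyclopent‑2‑en‑1‑one
Conditions: IBX (2 equiv), DMSO/toluene, 75 °C
Reagents that add atoms: none
Why: IBX dehydrogenation of a ketone can only run through the single enolisable α‑methylene, so one enone should result.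

**Step 2**
Reactants: 2 5,5‑dimethylcyclopent‑2‑en‑1‑one
Product: 4 (S)‑4‑hydroxy‑2,2‑dimethylcyclopentan‑1‑one, via pinacol boronate 3 (not isolated)
Conditions: B2pin2, CuCl (3 mol%), NaOtBu (6 mol%), (R,R)‑QuinoxP* (4 mol%), MeOH (2 equiv), THF, rt; then NaBO3·4H2O, THF/H2O, rt
Reagents that add atoms: bis(pinacolato)diboron CC1(C)OB(OC1(C)C)B1OC(C)(C)C(C)(C)O1; sodium perborate [Na+].[O-]OB=O
Why: Copper‑catalysed asymmetric conjugate borylation sets the C–B stereocentre under control of the chiral bisphosphine, and perborate oxidation replaces boron by oxygen with retention.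

**Step 3**
Reactants: 4 (S)‑4‑hydroxy‑2,2‑dimethylcyclopentan‑1‑one; 5 palmitoyl chloride
Product: 6 (1S)‑3,3‑dimethyl‑4‑oxocyclopentyl hexadecanoate
Conditions: pyridine, CH2Cl2, 0 °C
Reagents that add atoms: none
Why: O‑acylation with retention installs the final C3 ester early, and the cold, weakly basic medium should not trigger E1cB loss of the β‑acyloxy group.

**Step 4**
Reactants: 6 (1S)‑3,3‑dimethyl‑4‑oxocyclopentyl hexadecanoate
Product: 7 (1R)‑3,3,5‑trimethyl‑4‑oxocyclohexyl hexadecanoate (mixture of C5 epimers)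
Conditions: CH3CHN2 (Et2O solution, 2–3 equiv), Sc(OTf)3 (10 mol%), CH2Cl2/toluene, −78 → −40 °C
Reagents that add atoms: diazoethane CC=[N+]=[N-]
Why: The scandium‑activated carbonyl carbon (C6) is attacked by the nucleophilic carbon of diazoethane to give a β‑oxido alkanediazonium betaine, and the ring C4–C6 bond anti‑periplanar to the departing N2 migrates to the diazo carbon, which becomes ring carbon C5 with its methyl group. The closest known reaction type is the Lewis‑acid‑catalysed diazoalkane homologation of cycloalkanones (Büchner–Curtius–Schlotterbeck type), which on α‑quaternary cyclopentanones such as the D ring of 17‑oxo steroids proceeds by methylene migration. No ring is closed: the five‑membered ring C6–C1–C2–C3–C4 is widened to the six‑membered ring C1–C6 by this 1,2‑carbon shift. The C3 carbinol stereocentre is a spectator and keeps its configuration (the descriptor changes from S to R only because the ring priorities change), while the new CH(CH3) centre forms without control and is erased in step 5. The selectivity needed is migration of the C4 methylene and not of the quaternary C1, which the gem‑dimethyl group secures by disfavouring the betaine conformer that places C1 anti to N2. Over‑homologation is not expected because the product ketone, flanked by a quaternary and a tertiary carbon, is far less reactive than 6.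

**Step 5**
Reactants: 7 (1R)‑3,3,5‑trimethyl‑4‑oxocyclohexyl hexadecanoate
Product: 8 (1R)‑3,5,5‑trimethyl‑4‑[(trifluoromethanesulfonyl)oxy]cyclohex‑3‑en‑1‑yl hexadecanoate
Conditions: Tf2O, 2,6‑di‑tert‑butyl‑4‑methylpyridine, CH2Cl2, 0 °C → rt
Reagents that add atoms: trifluoromethanesulfonic anhydride O=S(=O)(OS(=O)(=O)C(F)(F)F)C(F)(F)F
Why: O‑triflation of the ketone and loss of its only α‑proton (at C5, C1 being quaternary) gives the tetrasubstituted C5=C6 enol triflate under non‑nucleophilic conditions that spare the ester.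

**Step 6**
Reactants: 9 (E)‑3‑methylpent‑2‑en‑4‑yn‑1‑ol
Product: 10 (2E,4E)‑3‑methyl‑5‑(tributylstannyl)penta‑2,4‑dien‑1‑ol
Conditions: Bu3SnH, PdCl2(PPh3)2 (2 mol%), THF, 0 °C
Reagents that add atoms: tributyltin hydride CCCC[SnH](CCCC)CCCC
Why: Palladium‑catalysed syn‑hydrostannation of the terminal alkyne of the branched enyne should place tin on the terminal carbon and give the E‑alkenylstannane.

**Step 7**
Reactants: 8 (1R)‑3,5,5‑trimethyl‑4‑[(trifluoromethanesulfonyl)oxy]cyclohex‑3‑en‑1‑yl hexadecanoate; 10 (2E,4E)‑3‑methyl‑5‑(tributylstannyl)penta‑2,4‑dien‑1‑ol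
Product: 11 (1R)‑4‑[(1E,3E)‑5‑hydroxy‑3‑methylpenta‑1,3‑dien‑1‑yl]‑3,5,5‑trimethylcyclohex‑3‑en‑1‑yl hexadecanoate
Conditions: Pd2(dba)3 (2.5 mol%), AsPh3 (20 mol%), NMP, 60 °C
Reagents that add atoms: none
Why: Stille coupling forms the C6–C7 bond with retention of both alkene geometries, the AsPh3/NMP system being chosen because it speeds transmetallation onto the hindered cyclohexenyl palladium triflate.

**Step 8**
Reactants: 11 (1R)‑4‑[(1E,3E)‑5‑hydroxy‑3‑methylpenta‑1,3‑dien‑1‑yl]‑3,5,5‑trimethylcyclohex‑3‑en‑1‑yl hexadecanoate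
Product: 12 {(2E,4E)‑5‑[(4R)‑4‑(hexadecanoyloxy)‑2,6,6‑trimethylcyclohex‑1‑en‑1‑yl]‑3‑methylpenta‑2,4‑dien‑1‑yl}triphenylphosphonium bromide
Conditions: PPh3·HBr, CH2Cl2, 0 °C → rt
Reagents that add atoms: triphenylphosphine hydrobromide Br.c1ccc(cc1)P(c1ccccc1)c1ccccc1
Why: Acid ionisation of the dienylic alcohol to a delocalised pentadienyl cation and capture by PPh3 at the terminal carbon gives the thermodynamically favoured (2E,4E) salt and leaves the homoallylic ester alone.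

**Step 9**
Reactants: 13 (±)‑α‑ionone
Product: 14 (±)‑2‑methyl‑2‑[(E)‑2‑(2,6,6‑trimethylcyclohex‑2‑en‑1‑yl)ethenyl]‑1,3‑dioxolane
Conditions: TMSOCH2CH2OTMS, TMSOTf (2 mol%), CH2Cl2, −78 °C
Reagents that add atoms: 1,2‑bis(trimethylsilyloxy)ethane C[Si](C)(C)OCCO[Si](C)(C)C
Why: Aprotic silyl‑transfer ketalisation masks the side‑chain enone carbonyl without migration of either double bond, so that the ring ketone made next is the only one present in step 11.

**Step 10**
Reactants: 14 (±)‑2‑methyl‑2‑[(E)‑2‑(2,6,6‑trimethylcyclohex‑2‑en‑1‑yl)ethenyl]‑1,3‑dioxolane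
Product: 15 (±)‑3,5,5‑trimethyl‑4‑[(E)‑2‑(2‑methyl‑1,3‑dioxolan‑2‑yl)ethenyl]cyclohex‑2‑en‑1‑one
Conditions: t‑BuOOH (70% aq.), aq. NaOCl, K2CO3, MeCN, 0 °C
Reagents that add atoms: tert‑butyl hydroperoxide CC(C)(C)OO
Why: Radical allylic oxidation by tert‑butylperoxyl radicals should attack the ring methylene C3, which is more accessible than the tertiary C6–H beside the gem‑dimethyl group, and give the ring enone.

**Step 11**
Reactants: 15 (±)‑3,5,5‑trimethyl‑4‑[(E)‑2‑(2‑methyl‑1,3‑dioxolan‑2‑yl)ethenyl]cyclohex‑2‑en‑1‑one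
Product: 17 (3E)‑4‑[(1R,4R)‑4‑hydroxy‑2,6,6‑trimethylcyclohex‑2‑en‑1‑yl]but‑3‑en‑2‑one, via ketal alcohol 16 (not isolated)
Conditions: RuCl[(R,R)‑TsDPEN](p‑cymene) (1 mol%), t‑BuOK (2 mol%), i‑PrOH, rt; then PPTS, acetone/H2O, rt; chromatography
Reagents that add atoms: water O
Why: Catalyst‑controlled asymmetric transfer hydrogenation of the ring enone carbonyl (alkenyl flank in the role of the aryl group) should make the carbinol R in both enantiomers of 15, so the (6R) half gives the trans (3R,6R) alcohol, which after mild ketal hydrolysis is separated from the cis (3R,6S) epimer, C6 thus being secured by separation of diastereomers.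

**Step 12**
Reactants: 17 (3E)‑4‑[(1R,4R)‑4‑hydroxy‑2,6,6‑trimethylcyclohex‑2‑en‑1‑yl]but‑3‑en‑2‑one
Product: 18 (1R,4R)‑4‑[(1E)‑3‑hydroxy‑3‑methylpenta‑1,4‑dien‑1‑yl]‑3,5,5‑trimethylcyclohex‑2‑en‑1‑ol (epimers at the new carbinol)
Conditions: CH2=CHMgBr (2.5 equiv), THF, −20 → 0 °C; aq. NH4Cl
Reagents that add atoms: vinylmagnesium bromide C=C[Mg]Br
Why: After deprotonation of the hydroxyl, Grignard 1,2‑addition to the enone carbonyl gives the tertiary divinyl carbinol, whose uncontrolled centre is destroyed in step 14.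

**Step 13**
Reactants: 18 (1R,4R)‑4‑[(1E)‑3‑hydroxy‑3‑methylpenta‑1,4‑dien‑1‑yl]‑3,5,5‑trimethylcyclohex‑2‑en‑1‑ol; 19 myristoyl chloride
Product: 20 (1R,4R)‑4‑[(1E)‑3‑hydroxy‑3‑methylpenta‑1,4‑dien‑1‑yl]‑3,5,5‑trimethylcyclohex‑2‑en‑1‑yl tetradecanoate
Conditions: pyridine, CH2Cl2, 0 °C
Reagents that add atoms: none
Why: The secondary ring hydroxyl is acylated with retention while the hindered tertiary carbinol does not react under these conditions.

**Step 14**
Reactants: 20 (1R,4R)‑4‑[(1E)‑3‑hydroxy‑3‑methylpenta‑1,4‑dien‑1‑yl]‑3,5,5‑trimethylcyclohex‑2‑en‑1‑yl tetradecanoate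
Product: 21 {(2E,4E)‑3‑methyl‑5‑[(1R,4R)‑2,6,6‑trimethyl‑4‑(tetradecanoyloxy)cyclohex‑2‑en‑1‑yl]penta‑2,4‑dien‑1‑yl}triphenylphosphonium bromide
Conditions: PPh3·HBr, CH2Cl2, 0 °C → rt
Reagents that add atoms: triphenylphosphine hydrobromide Br.c1ccc(cc1)P(c1ccccc1)c1ccccc1
Why: The tertiary bis‑allylic carbinol ionises far more readily than the ring allylic ester, and PPh3 captures the cation at the terminal vinyl carbon with allylic transposition to give the conjugated (2E,4E) salt.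

**Step 15**
Reactants: 21 {(2E,4E)‑3‑methyl‑5‑[(1R,4R)‑2,6,6‑trimethyl‑4‑(tetradecanoyloxy)cyclohex‑2‑en‑1‑yl]penta‑2,4‑dien‑1‑yl}triphenylphosphonium bromide; 22 (2E,4E,6E)‑2,7‑dimethylocta‑2,4,6‑trienedial (3 equiv)
Product: 24 (3R,6R)‑3‑(tetradecanoyloxy)‑12'‑apo‑ε‑caroten‑12'‑al, via ylide 23 (not isolated)
Conditions: 1,2‑epoxybutane (excess), i‑PrOH, 70 °C; then heptane, 90 °C
Reagents that add atoms: none
Why: In this Wittig reaction bromide opens the epoxide to an alkoxide that forms the ylide under nearly neutral conditions (ester and C6' survive), excess dialdehyde and the lower electrophilicity of the product favour mono‑olefination, and heating should convert any Z isomer at the new double bond into the E form.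

**Step 16**
Reactants: 12 {(2E,4E)‑5‑[(4R)‑4‑(hexadecanoyloxy)‑2,6,6‑trimethylcyclohex‑1‑en‑1‑yl]‑3‑methylpenta‑2,4‑dien‑1‑yl}triphenylphosphonium bromide; 24 (3R,6R)‑3‑(tetradecanoyloxy)‑12'‑apo‑ε‑caroten‑12'‑al
Product: 26 (3R,3'R,6'R)‑β,ε‑carotene‑3,3'‑diol 3‑hexadecanoate 3'‑tetradecanoate, via ylide 25 (not isolated)
Conditions: 1,2‑epoxybutane (excess), i‑PrOH, 70 °C; then heptane, 90 °C; crystallisation
Reagents that add atoms: none
Why: The second Wittig reaction under the same neutral conditions closes the C11=C12 bond with both esters already in place, and thermal equilibration of the hindered Z isomer should leave the all‑E carotenoid.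

**Compound list**
1 | 2,2‑dimethylcyclopentan‑1‑one | CC1(C)CCCC1=O | starting material
2 | 5,5‑dimethylcyclopent‑2‑en‑1‑one | CC1(C)CC=CC1=O | intermediate
3 | (S)‑2,2‑dimethyl‑4‑(4,4,5,5‑tetramethyl‑1,3,2‑dioxaborolan‑2‑yl)cyclopentan‑1‑one | CC1(C)OB(OC1(C)C)[C@@H]1CC(=O)C(C)(C)C1 | intermediate
4 | (S)‑4‑hydroxy‑2,2‑dimethylcyclopentan‑1‑one | O[C@@H]1CC(=O)C(C)(C)C1 | intermediate
5 | palmitoyl chloride | CCCCCCCCCCCCCCCC(=O)Cl | starting material
6 | (1S)‑3,3‑dimethyl‑4‑oxocyclopentyl hexadecanoate | CCCCCCCCCCCCCCCC(=O)O[C@@H]1CC(=O)C(C)(C)C1 | intermediate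
7 | (1R)‑3,3,5‑trimethyl‑4‑oxocyclohexyl hexadecanoate (C5 epimers) | CCCCCCCCCCCCCCCC(=O)O[C@@H]1CC(C)C(=O)C(C)(C)C1 | intermediate
8 | (1R)‑3,5,5‑trimethyl‑4‑[(trifluoromethanesulfonyl)oxy]cyclohex‑3‑en‑1‑yl hexadecanoate | CCCCCCCCCCCCCCCC(=O)O[C@@H]1CC(C)=C(OS(=O)(=O)C(F)(F)F)C(C)(C)C1 | intermediate
9 | (E)‑3‑methylpent‑2‑en‑4‑yn‑1‑ol | C#C/C(C)=C/CO | starting material
10 | (2E,4E)‑3‑methyl‑5‑(tributylstannyl)penta‑2,4‑dien‑1‑ol | CCCC[Sn](CCCC)(CCCC)/C=C/C(C)=C/CO | intermediate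
11 | (1R)‑4‑[(1E,3E)‑5‑hydroxy‑3‑methylpenta‑1,3‑dien‑1‑yl]‑3,5,5‑trimethylcyclohex‑3‑en‑1‑yl hexadecanoate | CCCCCCCCCCCCCCCC(=O)O[C@@H]1CC(C)=C(/C=C/C(C)=C/CO)C(C)(C)C1 | intermediate
12 | {(2E,4E)‑5‑[(4R)‑4‑(hexadecanoyloxy)‑2,6,6‑trimethylcyclohex‑1‑en‑1‑yl]‑3‑methylpenta‑2,4‑dien‑1‑yl}triphenylphosphonium bromide | CCCCCCCCCCCCCCCC(=O)O[C@@H]1CC(C)=C(/C=C/C(C)=C/C[P+](c2ccccc2)(c2ccccc2)c2ccccc2)C(C)(C)C1.[Br-] | intermediate
13 | (±)‑α‑ionone | CC(=O)/C=C/C1C(C)=CCCC1(C)C | starting material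
14 | (±)‑2‑methyl‑2‑[(E)‑2‑(2,6,6‑trimethylcyclohex‑2‑en‑1‑yl)ethenyl]‑1,3‑dioxolane | CC1(OCCO1)/C=C/C1C(C)=CCCC1(C)C | intermediate
15 | (±)‑3,5,5‑trimethyl‑4‑[(E)‑2‑(2‑methyl‑1,3‑dioxolan‑2‑yl)ethenyl]cyclohex‑2‑en‑1‑one | CC1(OCCO1)/C=C/C1C(C)=CC(=O)CC1(C)C | intermediate
16 | (1R,4R)‑3,5,5‑trimethyl‑4‑[(E)‑2‑(2‑methyl‑1,3‑dioxolan‑2‑yl)ethenyl]cyclohex‑2‑en‑1‑ol | CC1(OCCO1)/C=C/[C@H]1C(C)=C[C@H](O)CC1(C)C | intermediate
17 | (3E)‑4‑[(1R,4R)‑4‑hydroxy‑2,6,6‑trimethylcyclohex‑2‑en‑1‑yl]but‑3‑en‑2‑one, (3R,6R)‑3‑hydroxy‑α‑ionone | CC(=O)/C=C/[C@H]1C(C)=C[C@H](O)CC1(C)C | intermediate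
18 | (1R,4R)‑4‑[(1E)‑3‑hydroxy‑3‑methylpenta‑1,4‑dien‑1‑yl]‑3,5,5‑trimethylcyclohex‑2‑en‑1‑ol (side‑chain carbinol epimers) | C=CC(C)(O)/C=C/[C@H]1C(C)=C[C@H](O)CC1(C)C | intermediate
19 | myristoyl chloride | CCCCCCCCCCCCCC(=O)Cl | starting material
20 | (1R,4R)‑4‑[(1E)‑3‑hydroxy‑3‑methylpenta‑1,4‑dien‑1‑yl]‑3,5,5‑trimethylcyclohex‑2‑en‑1‑yl tetradecanoate | C=CC(C)(O)/C=C/[C@H]1C(C)=C[C@H](OC(=O)CCCCCCCCCCCCC)CC1(C)C | intermediate
21 | {(2E,4E)‑3‑methyl‑5‑[(1R,4R)‑2,6,6‑trimethyl‑4‑(tetradecanoyloxy)cyclohex‑2‑en‑1‑yl]penta‑2,4‑dien‑1‑yl}triphenylphosphonium bromide | C(/C=C(C)/C=C/[C@H]1C(C)=C[C@H](OC(=O)CCCCCCCCCCCCC)CC1(C)C)[P+](c1ccccc1)(c1ccccc1)c1ccccc1.[Br-] | intermediate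
22 | (2E,4E,6E)‑2,7‑dimethylocta‑2,4,6‑trienedial | O=C/C(C)=C/C=C/C=C(C)/C=O | starting material
23 | ylide of 21, (2E,4E)‑dienylidene‑triphenylphosphorane | C(/C=C(C)/C=C/[C@H]1C(C)=C[C@H](OC(=O)CCCCCCCCCCCCC)CC1(C)C)=P(c1ccccc1)(c1ccccc1)c1ccccc1 | intermediate
24 | (3R,6R)‑3‑(tetradecanoyloxy)‑12'‑apo‑ε‑caroten‑12'‑al | O=C/C(C)=C/C=C/C=C(C)/C=C/C=C(C)/C=C/[C@H]1C(C)=C[C@H](OC(=O)CCCCCCCCCCCCC)CC1(C)C | intermediate
25 | ylide of 12, (2E,4E)‑dienylidene‑triphenylphosphorane | CCCCCCCCCCCCCCCC(=O)O[C@@H]1CC(C)=C(/C=C/C(C)=C/C=P(c2ccccc2)(c2ccccc2)c2ccccc2)C(C)(C)C1 | intermediate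
26 | (3R,3'R,6'R)‑β,ε‑carotene‑3,3'‑diol 3‑hexadecanoate 3'‑tetradecanoate | CCCCCCCCCCCCCCCC(=O)O[C@@H]1CC(C)=C(/C=C/C(C)=C/C=C/C(C)=C/C=C/C=C(C)/C=C/C=C(C)/C=C/[C@H]2C(C)=C[C@H](OC(=O)CCCCCCCCCCCCC)CC2(C)C)C(C)(C)C1 | target

**Step count and risks**
Total steps: 16. Longest linear sequence: 8 (steps 1–5, 7, 8, 16; the ε branch, steps 9–16, is equally long).

Most likely to fail, step 4 (ring enlargement). Attack of the secondary diazoalkane on the hindered α‑quaternary carbonyl may be slow, so that Lewis‑acid decomposition of diazoethane, epoxide formation or β‑elimination of palmitic acid compete, and any migration of the quaternary carbon would give the regioisomeric ketone. The fallback sets out from 4 and comes back at 7. Silylation of 4 (TBSCl, imidazole, DMF) gives (S)‑4‑(tert‑butyldimethylsilyloxy)‑2,2‑dimethylcyclopentan‑1‑one F1, which carries no ester‑type β‑leaving group. Ring enlargement with the bulkier trimethylsilyldiazomethane (BF3·OEt2, CH2Cl2, −78 °C, protodesilylation on work‑up) inserts a plain methylene and gives (R)‑4‑(tert‑butyldimethylsilyloxy)‑2,2‑dimethylcyclohexan‑1‑one F2. Methylation of its only enolate (LiN(i‑Pr)2, THF, −78 °C, then MeI) gives (4R)‑4‑(tert‑butyldimethylsilyloxy)‑2,2,6‑trimethylcyclohexan‑1‑one F3. Desilylation (HF·pyridine, THF) gives (4R)‑4‑hydroxy‑2,2,6‑trimethylcyclohexan‑1‑one F4, and acylation with 5 in pyridine returns to 7.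

Second, step 5 (enol triflation). O‑sulfonylation of the hindered ketone creates an oxocarbenium ion next to a quaternary carbon, so a 1,2‑methyl shift or slow loss of the tertiary α‑proton may outrun enol triflate formation, and liberated acid could attack the ester. The fallback sets out from 7 and comes back at 8. Soft enolisation (TMSOTf, Et3N, CH2Cl2, 0 °C → rt), which leaves the ester untouched, gives (1R)‑3,5,5‑trimethyl‑4‑(trimethylsilyloxy)cyclohex‑3‑en‑1‑yl hexadecanoate F5. Fluoride‑induced release of the enolate in the presence of N‑phenylbis(trifluoromethanesulfonimide) (CsF, DME, rt) gives 8.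

Third, step 11 (transfer hydrogenation and separation). The catalyst may discriminate poorly between the alkenyl and the methylene flank of the ring ketone, conjugate reduction may compete, and the acidic hydrolysis may epimerise the allylic carbinol. The fallback sets out from 15 and comes back at 16. Luche reduction (NaBH4, CeCl3·7H2O, MeOH, −20 °C) gives the racemic cis/trans alcohols (±)‑3,5,5‑trimethyl‑4‑[(E)‑2‑(2‑methyl‑1,3‑dioxolan‑2‑yl)ethenyl]cyclohex‑2‑en‑1‑ol F6. Acylative kinetic resolution with a Pseudomonas lipase and vinyl acetate should acetylate the (1R) alcohols. The trans acetate (1R,4R)‑3,5,5‑trimethyl‑4‑[(E)‑2‑(2‑methyl‑1,3‑dioxolan‑2‑yl)ethenyl]cyclohex‑2‑en‑1‑yl acetate F7 is separated from the unreacted (1S) alcohols and from the cis acetate. Methanolysis (K2CO3, MeOH) gives 16, which is hydrolysed as in step 11.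

**Further compounds**
F1 | step 4 | (S)‑4‑(tert‑butyldimethylsilyloxy)‑2,2‑dimethylcyclopentan‑1‑one | CC(C)(C)[Si](C)(C)O[C@@H]1CC(=O)C(C)(C)C1
F2 | step 4 | (R)‑4‑(tert‑butyldimethylsilyloxy)‑2,2‑dimethylcyclohexan‑1‑one | CC(C)(C)[Si](C)(C)O[C@@H]1CCC(=O)C(C)(C)C1
F3 | step 4 | (4R)‑4‑(tert‑butyldimethylsilyloxy)‑2,2,6‑trimethylcyclohexan‑1‑one (C6 epimers) | CC(C)(C)[Si](C)(C)O[C@@H]1CC(C)C(=O)C(C)(C)C1
F4 | step 4 | (4R)‑4‑hydroxy‑2,2,6‑trimethylcyclohexan‑1‑one (C6 epimers) | O[C@@H]1CC(C)C(=O)C(C)(C)C1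
F5 | step 5 | (1R)‑3,5,5‑trimethyl‑4‑(trimethylsilyloxy)cyclohex‑3‑en‑1‑yl hexadecanoate | CCCCCCCCCCCCCCCC(=O)O[C@@H]1CC(C)=C(O[Si](C)(C)C)C(C)(C)C1
F6 | step 11 | (±)‑3,5,5‑trimethyl‑4‑[(E)‑2‑(2‑methyl‑1,3‑dioxolan‑2‑yl)ethenyl]cyclohex‑2‑en‑1‑ol (cis/trans mixture) | CC1(OCCO1)/C=C/C1C(C)=CC(O)CC1(C)C
F7 | step 11 | (1R,4R)‑3,5,5‑trimethyl‑4‑[(E)‑2‑(2‑methyl‑1,3‑dioxolan‑2‑yl)ethenyl]cyclohex‑2‑en‑1‑yl acetate | CC1(OCCO1)/C=C/[C@H]1C(C)=C[C@H](OC(C)=O)CC1(C)C
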